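**Strategy.** The tetrahydrofuran hides a butenolide: ring carbons C5, C4 and C3 plus the hydroxymethyl carbon on C3 form a four-carbon chain oxygenated at both ends, so C4 is the β-carbon of a 2(5H)-furanone. Everything rests on making the bond between C4 and the benzylic carbon of the 3-hydroxy-4,5-dimethoxybenzyl group with reversed polarity: the aldehyde-derived 2-lithio-1,3-dithiane adds to a chiral 5-menthyloxyfuranone, and the enolate is trapped in the same flask by 3,4,5-trimethoxybenzaldehyde. One operation thus joins all three building blocks, forms the benzyl–C4 and C3–C2 bonds and fixes C3 and C4; hydrogenolysis, reduction and a cationic ring closure that sets C2 finish the synthesis.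

Key step: step 4

Ring numbering used throughout: O1, C2 (aryl), C3 (CH2OH), C4 (benzyl), C5.

Remark: the carbinol carbon created in step 4 (the future C2) is formed and carried as both epimers, because step 7 ionises it and resets it; this centre is therefore left open in the SMILES of 10–13.

Step 1
Reactants: 1 5-hydroxyfuran-2(5H)-one (racemic hemiacetal); 2 (+)-menthol, (1S,2R,5S)-2-isopropyl-5-methylcyclohexan-1-ol
Product: 3 (5S)-5-{[(1S,2R,5S)-2-isopropyl-5-methylcyclohexyl]oxy}furan-2(5H)-one
Conditions: CSA (cat.), toluene, reflux, Dean–Stark; crystallisation from petroleum ether, −20 °C; mother liquor re-equilibrated with cat. acid and recrystallised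
Reagents that add atoms: none
Why: Acid-catalysed acetalisation of the cyclic hemiacetal via the furanone oxocarbenium ion; the acetal carbon epimerises under acid, so C5 is set by crystallisation of the (5S)-d-menthyl diastereomer (crystallisation-induced diastereomer transformation), the mirror image of the crystalline (5R)-l-menthyl compound.

Step 2
Reactants: 4 3-hydroxy-4,5-dimethoxybenzaldehyde
Product: 5 3-(benzyloxy)-4,5-dimethoxybenzaldehyde
Conditions: BnBr, K2CO3, DMF, rt
Reagents that add atoms: benzyl bromide, BrCc1ccccc1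
Why: Williamson ether synthesis on the phenoxide; the benzyl ether shields the phenol from the organolithium chemistry of step 4.

Step 3
Reactants: 5 3-(benzyloxy)-4,5-dimethoxybenzaldehyde
Product: 6 2-[3-(benzyloxy)-4,5-dimethoxyphenyl]-1,3-dithiane
Conditions: HS(CH2)3SH, BF3·OEt2 (cat.), CH2Cl2, 0 °C to rt
Reagents that add atoms: propane-1,3-dithiol, SCCCS
Why: Lewis-acid-catalysed dithioacetalisation turns the aldehyde carbon into an acidic C–H for Corey–Seebach umpolung.

Step 4
Reactants: 6 2-[3-(benzyloxy)-4,5-dimethoxyphenyl]-1,3-dithiane; 3 (5S)-5-(d-menthyloxy)furan-2(5H)-one; 7 3,4,5-trimethoxybenzaldehyde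
Product: 11 (3R,4S,5S)-4-{2-[3-(benzyloxy)-4,5-dimethoxyphenyl]-1,3-dithian-2-yl}-3-[hydroxy(3,4,5-trimethoxyphenyl)methyl]-5-(d-menthyloxy)oxolan-2-one (both carbinol epimers), via lithiated dithiane 8 (not isolated), via lactone lithium enolate 9 (not isolated), via lithium aldolate 10 (not isolated)
Conditions: 6, n-BuLi, THF, −78 to −30 °C; then 3, −78 °C; then 7, −78 °C; AcOH quench at −78 °C
Reagents that add atoms: none
Why: n-BuLi deprotonates the aryl-stabilised dithiane C–H to give 8, in which the former aldehyde carbon is a nucleophile (Corey–Seebach umpolung); 8 adds in Michael fashion to C4 of furanone 3, and the lithium enolate 9 then undergoes aldol addition to aldehyde 7 to give aldolate 10, protonated cold to 11. The closest known reaction type is the tandem conjugate addition–aldol (three-component Michael/aldol) coupling of lithiated 2-aryl-1,3-dithianes, butenolides and aryl aldehydes. No ring is closed. C4 is set by the acetal stereocentre C5, the dithianyl anion attacking the face anti to the menthyloxy group, and C3 is set by C4, the aldehyde approaching the enolate anti to the bulky dithianyl group (3,4-trans in the lactone, which becomes the 3,4-cis relationship of the tetrahydrofuran because the ring oxygen later bridges the other pair of substituents); the carbinol carbon is not controlled and need not be. The step needs 1,4- over 1,2-addition, which the soft, delocalised, hindered dithianyl anion and the γ-alkoxybutenolide should secure, and it needs the aldol not to revert, which the −78 °C acetic acid quench should secure.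

Step 5
Reactants: 11 dithianyl aldol lactone (both carbinol epimers)
Product: 12 (3R,4S,5S)-4-[(3-hydroxy-4,5-dimethoxyphenyl)methyl]-3-[hydroxy(3,4,5-trimethoxyphenyl)methyl]-5-(d-menthyloxy)oxolan-2-one (both carbinol epimers)
Conditions: Raney Ni (W-2, excess, washed neutral), H2 (1 atm), EtOH–THF, rt
Reagents that add atoms: none
Why: Mozingo-type Raney nickel desulfurisation of both C–S bonds together with nickel-mediated hydrogenolysis of the aryl benzyl ether, while the lactone, the acetal and the electron-rich benzylic carbinol (slow to hydrogenolyse on nickel at room temperature) should persist; no stereocentre is touched.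

Step 6
Reactants: 12 phenolic aldol lactone (both carbinol epimers)
Product: 13 (2S,3S)-2-[(3-hydroxy-4,5-dimethoxyphenyl)methyl]-3-[hydroxy(3,4,5-trimethoxyphenyl)methyl]butane-1,4-diol (both carbinol epimers)
Conditions: LiAlH4 (excess), THF, 0 °C to rt, substrate added to the hydride; Rochelle salt work-up at pH about 7
Reagents that add atoms: none
Why: Hydride reduction of the γ-alkoxy lactone: the carbonyl becomes CH2OH, the liberated C5 hemiacetal collapses with loss of menthoxide to the aldehyde and is reduced to the second CH2OH, leaving the C3 and C4 stereocentres untouched.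

Step 7
Reactants: 13 tetraol (both carbinol epimers)
Product: 14 [(2R,3S,4S)-4-[(3-hydroxy-4,5-dimethoxyphenyl)methyl]-2-(3,4,5-trimethoxyphenyl)oxolan-3-yl]methanol (2,3-trans, 3,4-cis)
Conditions: CSA (0.1 equiv), CH2Cl2–THF, 0 °C to rt, short reaction time; Et3N quench
Reagents that add atoms: none
Why: Acid-catalysed SN1 cycloetherification: CSA ionises the benzylic alcohol of either epimer to the para-methoxy-stabilised cation, which is captured 5-exo by the hydroxyl of the CH2OH on the benzyl-bearing carbon (the other primary hydroxyl could only close an oxetane) through the A1,3-minimised conformer, so the aryl group should end trans to the C3 hydroxymethyl group and C2 is set as R under control of C3.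

**Compound list**

1 | 5-hydroxyfuran-2(5H)-one | O=C1C=CC(O)O1 | starting material
2 | (+)-menthol, (1S,2R,5S) | O[C@H]1C[C@@H](C)CC[C@@H]1C(C)C | starting material
3 | (5S)-5-(d-menthyloxy)furan-2(5H)-one | O=C1C=C[C@@H](O[C@H]2C[C@@H](C)CC[C@@H]2C(C)C)O1 | intermediate
4 | 3-hydroxy-4,5-dimethoxybenzaldehyde | COc1cc(C=O)cc(O)c1OC | starting material
5 | 3-(benzyloxy)-4,5-dimethoxybenzaldehyde | COc1cc(C=O)cc(OCc2ccccc2)c1OC | intermediate
6 | 2-[3-(benzyloxy)-4,5-dimethoxyphenyl]-1,3-dithiane | COc1cc(C2SCCCS2)cc(OCc2ccccc2)c1OC | intermediate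
7 | 3,4,5-trimethoxybenzaldehyde | COc1cc(C=O)cc(OC)c1OC | starting material
8 | 2-[3-(benzyloxy)-4,5-dimethoxyphenyl]-2-lithio-1,3-dithiane (not isolated) | [Li]C1(c2cc(OC)c(OC)c(OCc3ccccc3)c2)SCCCS1 | intermediate
9 | lithium enolate of (4S,5S)-4-{2-[3-(benzyloxy)-4,5-dimethoxyphenyl]-1,3-dithian-2-yl}-5-(d-menthyloxy)oxolan-2-one, 4,5-trans (not isolated) | [Li]OC1=C[C@H](C2(c3cc(OC)c(OC)c(OCc4ccccc4)c3)SCCCS2)[C@@H](O[C@H]2C[C@@H](C)CC[C@@H]2C(C)C)O1 | intermediate
10 | lithium alkoxide of 11, both carbinol epimers (not isolated) | O=C1O[C@H](O[C@H]2C[C@@H](C)CC[C@@H]2C(C)C)[C@@H](C2(c3cc(OC)c(OC)c(OCc4ccccc4)c3)SCCCS2)[C@@H]1C(O[Li])c1cc(OC)c(OC)c(OC)c1 | intermediate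
11 | (3R,4S,5S)-4-{2-[3-(benzyloxy)-4,5-dimethoxyphenyl]-1,3-dithian-2-yl}-3-[hydroxy(3,4,5-trimethoxyphenyl)methyl]-5-(d-menthyloxy)oxolan-2-one, 3,4-trans-4,5-trans, both carbinol epimers | O=C1O[C@H](O[C@H]2C[C@@H](C)CC[C@@H]2C(C)C)[C@@H](C2(c3cc(OC)c(OC)c(OCc4ccccc4)c3)SCCCS2)[C@@H]1C(O)c1cc(OC)c(OC)c(OC)c1 | intermediate
12 | (3R,4S,5S)-4-[(3-hydroxy-4,5-dimethoxyphenyl)methyl]-3-[hydroxy(3,4,5-trimethoxyphenyl)methyl]-5-(d-menthyloxy)oxolan-2-one, both carbinol epimers | O=C1O[C@H](O[C@H]2C[C@@H](C)CC[C@@H]2C(C)C)[C@@H](Cc2cc(OC)c(OC)c(O)c2)[C@@H]1C(O)c1cc(OC)c(OC)c(OC)c1 | intermediate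
13 | (2S,3S)-2-[(3-hydroxy-4,5-dimethoxyphenyl)methyl]-3-[hydroxy(3,4,5-trimethoxyphenyl)methyl]butane-1,4-diol, both carbinol epimers | OC[C@H]([C@@H](CO)Cc1cc(OC)c(OC)c(O)c1)C(O)c1cc(OC)c(OC)c(OC)c1 | intermediate
14 | [(2R,3S,4S)-4-[(3-hydroxy-4,5-dimethoxyphenyl)methyl]-2-(3,4,5-trimethoxyphenyl)oxolan-3-yl]methanol | COc1cc(C[C@@H]2CO[C@@H](c3cc(OC)c(OC)c(OC)c3)[C@@H]2CO)cc(O)c1OC | target

**Step count.** Total steps: 7. Longest linear sequence: 6 (steps 2 to 7, from 4); step 1 is a one-step side branch that joins at step 4.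

**Steps most likely to fail**

Step 4. The aldol stage may revert (retro-aldol of the crowded lithium aldolate before the quench) or the hindered enolate may be captured incompletely, leaving the simple conjugate adduct. The fallback replaces the reversible aldol by an irreversible Claisen-type C-acylation and corrects the oxidation level afterwards. It sets out from enolate 9, generated as before from 6 and 3. The cold enolate solution is added to excess 3,4,5-trimethoxybenzoyl chloride in THF at −78 °C (inverse addition, so the acidic product cannot quench unreacted enolate), which should give the β-keto lactone F1. NaBH4 in MeOH–THF at −20 to 0 °C then reduces only the aryl ketone to the carbinol. The route is rejoined at 11.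

Step 5. The two hydrogenolyses may not finish together (benzyl ether partly retained), or hydrogenolysis may run on into the benzylic carbinol C–O bond. The fallback separates the two unmasking events. It sets out from 11: nickel boride (NiCl2·6H2O, NaBH4, MeOH–THF, 0 °C) removes only the sulfur and should give the O-benzyl aldol lactone F2; any partial lactone reduction is harmless because hydride reduction follows. LiAlH4 in THF gives the O-benzyl triol F3. CSA in CH2Cl2 closes the ring to the O-benzyl tetrahydrofuran F4. Hydrogenolysis (H2, Pd/C, EtOAc, rt, neutral) then frees the phenol. The route is rejoined at 14.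

Step 7. The benzylic cation may be captured by the electron-rich pendant arene (six-membered Friedel–Crafts closure to an aryltetralin), or the product may re-ionise under acid and drain along that path or lose its C2 configuration. The fallback closes the ring from the base side, where the product cannot re-ionise. It sets out from 13: TBSCl (about 3 equiv), imidazole, DMF, 0 °C should silylate the phenol and both primary hydroxyls and leave the hindered benzylic hydroxyl free, giving the tris-silyl ether F5. MsCl and Et3N in CH2Cl2 (−20 °C to rt) convert the benzylic hydroxyl into a mesylate that ionises as an ion pair and is displaced 5-exo by the oxygen of the C5 silyl ether with loss of that silyl group, giving the bis-silyl tetrahydrofuran F6. TBAF in THF removes the remaining silyl groups. The route is rejoined at 14.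

**Further compounds**

F1 | step 4 | (3R,4S,5S)-4-{2-[3-(benzyloxy)-4,5-dimethoxyphenyl]-1,3-dithian-2-yl}-5-(d-menthyloxy)-3-(3,4,5-trimethoxybenzoyl)oxolan-2-one | O=C1O[C@H](O[C@H]2C[C@@H](C)CC[C@@H]2C(C)C)[C@@H](C2(c3cc(OC)c(OC)c(OCc4ccccc4)c3)SCCCS2)[C@@H]1C(=O)c1cc(OC)c(OC)c(OC)c1
F2 | step 5 | (3R,4S,5S)-4-{[3-(benzyloxy)-4,5-dimethoxyphenyl]methyl}-3-[hydroxy(3,4,5-trimethoxyphenyl)methyl]-5-(d-menthyloxy)oxolan-2-one, both carbinol epimers | O=C1O[C@H](O[C@H]2C[C@@H](C)CC[C@@H]2C(C)C)[C@@H](Cc2cc(OC)c(OC)c(OCc3ccccc3)c2)[C@@H]1C(O)c1cc(OC)c(OC)c(OC)c1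
F3 | step 5 | (2S,3S)-2-{[3-(benzyloxy)-4,5-dimethoxyphenyl]methyl}-3-[hydroxy(3,4,5-trimethoxyphenyl)methyl]butane-1,4-diol, both carbinol epimers | OC[C@H]([C@@H](CO)Cc1cc(OC)c(OC)c(OCc2ccccc2)c1)C(O)c1cc(OC)c(OC)c(OC)c1
F4 | step 5 | [(2R,3S,4S)-4-{[3-(benzyloxy)-4,5-dimethoxyphenyl]methyl}-2-(3,4,5-trimethoxyphenyl)oxolan-3-yl]methanol | COc1cc(C[C@@H]2CO[C@@H](c3cc(OC)c(OC)c(OC)c3)[C@@H]2CO)cc(OCc2ccccc2)c1OC
F5 | step 7 | tris(tert-butyldimethylsilyl) ether of 13 at the phenol and both primary hydroxyls, benzylic hydroxyl free, both carbinol epimers | CC(C)(C)[Si](C)(C)OC[C@H]([C@@H](CO[Si](C)(C)C(C)(C)C)Cc1cc(OC)c(OC)c(O[Si](C)(C)C(C)(C)C)c1)C(O)c1cc(OC)c(OC)c(OC)c1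
F6 | step 7 | bis(tert-butyldimethylsilyl) ether of 14 at the phenol and the C3 hydroxymethyl group, (2R,3S,4S) | COc1cc(C[C@@H]2CO[C@@H](c3cc(OC)c(OC)c(OC)c3)[C@@H]2CO[Si](C)(C)C(C)(C)C)cc(O[Si](C)(C)C(C)(C)C)c1OC
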